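## Analysis of the target

Labdane numbering is used throughout. Ring A is C1–C5/C10 and ring B is C5–C10. The methyl groups are C17 (on C8), C18/C19 (on C4) and C20 (on C10). The side chain runs C11–C12–C13, and C14–C15(=O)–O–C16 closes the lactone.

- The target is a trans-decalin. Ring B is a 6-hydroxy-7-oxo-8-ene, that is, a tetrasubstituted enone with a ketol at C6. C9 carries, over an ethylene bridge, a γ-butyrolactone with a fully substituted carbinol carbon C13.
- The SMILES reads 5R,6R,10R,13S. The pair 5R,10R is the enantio-labdane series, the mirror image of the decalin in the commercial drimane and labdane feedstocks, so that pool is closed.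
- H5 is anti to C20. The C6 hydroxyl is axial and syn to C20 and to the axial methyl on C4, so it sits on the face that no external oxidant can reach.
- C5, C6 and C10 are contiguous and can be relayed from one another. C13 lies four bonds from C10 across a flexible chain and needs its own source of chirality.
- Two groups are sensitive. The ketol epimerises at C6 to the equatorial alcohol through the enediol under base and can be over-oxidised to the diosphenol. The β-hydroxy lactone loses water by E1cB to give the butenolide.
- The feature that invites the strategy is the following. Ring B, C17 on C8, and the three-carbon branch C4/C18/C19 on the stereocentre C5 together make up the complete ten-carbon skeleton of carvone. The enone appears in its 1,3-transposed form (C9=O, C7=C8 instead of C7=O, C8=C9). Both antipodes of carvone are commercial.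
- The synthesis is hard because four demands fall on a small skeleton: an unnatural-series quaternary C10 next to the neopentyl C5, a contra-steric C6 alcohol, a tetrasubstituted enone, and a remote tertiary carbinol.

## Retrosynthetic reasoning

**17 ⇒ 16 (O–Si at C6).** The ketol is the most base-sensitive unit, so its hydroxyl stays masked as the silyl ether until the last step. The forward reaction is a mildly acidic desilylation that does not enolise C6 or dehydrate C13.

**16 ⇒ 15 ⇒ 14 (C13–O).** C13 cannot be relayed from the decalin, so its oxygen is cut off and the flat butenolide 14 is left. A butenolide tolerates the oxidation that precedes it, whereas a β-hydroxy lactone would not. The forward reaction must add boron to one face of C13 under catalyst control (15), swap B for O with retention, and leave the tetrasubstituted ring enone untouched.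

**14 ⇒ 13 (1,3-transposition C7=O/C8=C9 ⇒ C9–OH/C7=C8).** This turns C9, an unreactive alkene carbon, into a former carbonyl carbon at which the side chain can be attached. It also reveals the carvone oxidation pattern. The forward reaction is an oxidative allylic transposition of a tertiary allylic alcohol.

**13 ⇒ 10 + 11 (C12–C13), through 12.** The cut falls between the sp3 chain and the sp2 carbon of the lactone, so all four lactone carbons arrive as commercial 11. An organometallic that carries a lactone could not be added to a ketone. A vinyl group on C9 serves instead as a latent C11–C12 nucleophile. It must be consumed before the transposition, because a vinyl carbinol would otherwise transpose towards C12.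

**10 ⇒ 9 ⇒ 8 ⇒ 7 (C6–O).** No oxidant can reach the face of C6 that is syn to C20. Oxygen is therefore introduced as a C6 ketone by allylic C–H oxidation of 7. The stereocentre is then set by delivering hydrogen from the open face (8 ⇒ 9). This is done while C9 is sp3, so ring B is not flat and the trans fusion at C5 stays the stable one next to the ketone.

**7 ⇒ 5 + 6 (C9–C11).** This is a 1,2-addition of a two-carbon nucleophile to the only carbonyl group of 5. The configuration at C9 is irrelevant because it is erased in 13 ⇒ 14.

**5 ⇒ 4 (C3–C4, the key disconnection).** Ring A is cut at the bond to the gem-dimethyl carbon. In the precursor C4 is the central carbon of an isopropenyl group, C19 is its =CH2, and C3 is a primary iodide. The bicyclic, doubly quaternary 5 becomes a monocyclic dialkylated carvone. Cutting C1–C10 instead would require an intramolecular enolate alkylation, which closes cis-decalins. Cutting C4–C5 would destroy the purchased stereocentre. The forward reaction has to add H to the =CH2 and C3 to C4 in one operation.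

**4 ⇒ 2 + 3 and 2 ⇒ 1 (C10–C1, C10–C20).** These are two enolate alkylations at the carbon next to C5. The order is fixed by stereochemistry. The second electrophile enters anti to the isopropenyl group, so methyl goes in first and the chain of 3 second. C1 then ends trans to C4 and C20 anti to H5. C5 is bought with 1, C10 is relayed from C5, and C6 is relayed from C10.

## Alternatives that were turned down

**Alternative 1: biomimetic bicyclisation, the textbook route.**
- Disconnection: C4–C5, C9–C10 and C8–O.
- Forward key step: proton-initiated cyclisation of (3E,7E)-homofarnesic acid A1 with a chiral acid of the unnatural sense, giving ent-sclareolide A2. The commercial lactone (+)-sclareolide A3 is 5S,10S and would lead to the enantiomer of the decalin.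
- Reasons for rejection:
  - A2 has no oxygen at C6 or C7, so the alkene must first be moved to C8=C9 and C7 oxidised.
  - Hydroxylation of the C7 enolate then takes place anti to the two axial methyl groups. It gives the equatorial C6 alcohol, which calls for a further oxidation/reduction detour through an enolisable 6,7-dione.
  - The C11–C12 lactone also has to be dismantled and extended.
  - The cyclisation sets only C5 and C10, and the functional-group work after it costs more steps than the whole route below.

**Alternative 2: quinone Diels–Alder reaction.**
- Disconnection: C1–C10 and C4–C5.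
- Forward key step: a chiral Lewis acid joins 2,6-dimethyl-1,4-benzoquinone A4 and 4-methylpenta-1,3-diene A5 to give the adduct A6. This adduct holds 14 of the 20 carbons, with carbonyl groups at C6 and C9.
- Reasons for rejection:
  - The Z-methyl group of A5 penalises the s-cis conformer, and the dienophile carbon C10 is trisubstituted.
  - Suprafacial addition makes A6 cis-fused. Ring B of A6 holds four sp2 carbons and is nearly flat, so the cis isomer can place C4 pseudoaxial without penalty and avoids the syn-axial C19/C20 contact. Epimerisation at C5 to the trans series would therefore run uphill.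
  - The side chain must enter at C9, the more hindered of the two carbonyl groups, which forces extra differentiation steps.
  - The risk would sit in three places rather than one.

**Alternative 3: enzymatic bicyclisation of the whole C20 chain.**
- Disconnection: C4–C5 and C9–C10.
- Forward key step: an ent-copalyl diphosphate synthase (a class two diterpene cyclase) converts geranylgeranyl diphosphate A7 into ent-copalyl diphosphate A8. A phosphatase then gives ent-copalol A9.
- In its favour, the series is right and all carbons are in place.
- Reasons for rejection:
  - A9 lacks oxygen at C6, C7, C13 and C16, and its two alkenes are in the wrong positions.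
  - C16 is an unactivated allylic methyl next to a competing allylic methylene, and the C6 face problem returns unchanged.
  - Five separate oxidations after the key step, plus enzyme production and a costly diphosphate, outweigh what the cyclase gains.

Key step: step 3

Assumption: the ligand antipode written in step 10 is the one expected, by analogy with β-substituted cyclic enones, to deliver boron to the Si face of C13; if the sense is the opposite, the other antipode, equally available, is used.

## Steps

Step 1
Reactants: 1 (S)-(+)-carvone
Product: 2 (5S,6R)-6-methylcarvone (major trans epimer; the minor C6 epimer is carried along)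
Conditions: LiN(i-Pr)2, THF, −78 °C; MeI, −78 to 0 °C
Reagents that add atoms: iodomethane, CI
Why: Kinetic enolate alkylation at the α' carbon of the cross-conjugated enone (the future C10) installs C20. The new centre forms mainly trans to the isopropenyl group but is erased by enolisation in step 2, so its ratio is irrelevant.

Step 2
Reactants: 2 (5S,6R)-6-methylcarvone; 3 1,3-diiodopropane (excess)
Product: 4 (5R,6R)-6-(3-iodopropyl)-6-methylcarvone (iodopropyl trans and methyl cis to the isopropenyl group)
Conditions: LiN(i-Pr)2, THF/DMPU, −78 °C; enolate added to 3 (5 equiv), −78 to 0 °C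
Reagents that add atoms: none
Why: Second kinetic enolate alkylation; the tetrasubstituted enolate is attacked on the face anti to the neighbouring isopropenyl group, as is usual for 6-alkylcarvones, which sets the quaternary C10 by relay from C5. Excess 3 and inverse addition should suppress double alkylation.

Step 3
Reactants: 4 (5R,6R)-6-(3-iodopropyl)-6-methylcarvone
Product: 5 ent-11-nordrim-7-en-9-one = (4aR,8aR)-2,5,5,8a-tetramethyl-4a,5,6,7,8,8a-hexahydronaphthalen-1(4H)-one
Conditions: Mn(dpm)3 (20 mol %), Ni(acac)2 (10 mol %), PhSiH3 (slow addition), K2CO3, (CF3)2CHOH, ClCH2CH2Cl/propylene carbonate, 23 °C, 0.01 M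
Reagents that add atoms: none
Why: Proposed new method: the closest known reaction type is the manganese/nickel dual-catalysed Markovnikov hydroalkylation of 1,1-disubstituted alkenes with unactivated primary alkyl iodides, known between two molecules and used here to close a ring. A manganese hydride formed from Mn(dpm)3 and the silane transfers a hydrogen atom to the terminal CH2 of the isopropenyl group, so that this carbon becomes the second methyl on C4 and C4 becomes a tertiary radical. Low-valent nickel activates the C3–I bond, the alkylnickel species captures the C4 radical, and reductive elimination forms C3–C4. Ring A thus closes as a six-membered carbocycle by C(sp3)–C(sp3) reductive elimination from a seven-membered nickelacycle and not by radical addition, so no exo/endo competition arises. No new stereocentre is formed because C4 carries two methyl groups; the trans fusion is fixed beforehand, since C1 on C10 and C4 on C5 are trans on ring B and can only meet from the diequatorial conformer, which leaves C20 axial and anti to H5. The step needs hydrogen-atom transfer to the electron-rich 1,1-disubstituted alkene in the presence of the trisubstituted enone, the order of reactivity seen in Mukaiyama-type hydrations of carvone itself. It also needs ring closure to outrun simple reduction of either terminus, which the intramolecular setting, high dilution and slow silane addition should secure.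

Step 4
Reactants: 5 ent-11-nordrim-7-en-9-one; 6 vinylmagnesium bromide
Product: 7 C9 vinyl carbinol (5R,9R,10R; vinyl anti and OH syn to C20)
Conditions: CH2=CHMgBr, THF, −20 to 23 °C; aq. NH4Cl
Reagents that add atoms: none
Why: Grignard 1,2-addition to a ketone that has no α-hydrogen; attack should come anti to the axial C20. The C9 configuration has no consequence because it is erased in step 9.

Step 5
Reactants: 7 C9 vinyl carbinol
Product: 8 6-oxo-7-ene carbinol (5R,9R,10R)
Conditions: Rh2(cap)4 (1 mol %), t-BuOOH (70 % aq.), NaHCO3, ClCH2CH2Cl, 40 °C
Reagents that add atoms: tert-butyl hydroperoxide, CC(C)(C)OO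
Why: Radical allylic C–H oxidation of a cyclohexene to the enone; the only secondary allylic C–H bonds are at C6 and the vinyl group has no allylic hydrogen. Chromium oxidants are avoided here because they would transpose the tertiary allylic alcohol too early.

Step 6
Reactants: 8 6-oxo-7-ene carbinol
Product: 9 6,9-diol (5R,6S,9R,10R; C6-OH axial and syn to C20)
Conditions: NaBH4, CeCl3·7H2O, MeOH, −78 °C
Reagents that add atoms: none
Why: Luche 1,2-reduction of the only carbonyl group. C20 and the axial C4 methyl block one face, so hydride should arrive from the opposite face and leave the alcohol axial; C6 is thus set by relay from C10.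

Step 7
Reactants: 9 6,9-diol
Product: 10 6-O-triethylsilyl ether of 9
Conditions: Et3SiOTf (1.05 equiv), 2,6-lutidine, CH2Cl2, −78 °C
Reagents that add atoms: triethylsilyl trifluoromethanesulfonate, CC[Si](CC)(CC)OS(=O)(=O)C(F)(F)F
Why: Silylation of the secondary alcohol in preference to the tertiary carbinol flanked by C8 and the quaternary C10. The ether shields C6-OH from the oxidant of step 9 and stops the C6 allylic alcohol from transposing.

Step 8
Reactants: 10 6-O-triethylsilyl ether of 9; 11 4-bromofuran-2(5H)-one
Product: 13 butenolide carbinol (C12 bonded to C13 of the furanone; C9-OH and C6-OSiEt3 unchanged), via B-alkyl-9-BBN adduct 12 (not isolated)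
Conditions: 9-BBN, THF, 23 to 50 °C; then 11, PdCl2(dppf) (5 mol %), AsPh3, Cs2CO3, DMF/H2O, 23 °C
Reagents that add atoms: 9-borabicyclo[3.3.1]nonane, [H]B1C2CCCC1CCC2 (its boron stays in 12 only)
Why: Anti-Markovnikov hydroboration of the only monosubstituted alkene, with the trisubstituted C7=C8 too hindered for 9-BBN, followed by B-alkyl Suzuki–Miyaura coupling with a vinylogous acyl bromide. All four lactone carbons are added in one step.

Step 9
Reactants: 13 butenolide carbinol
Product: 14 6-O-triethylsilyl-7-oxo-8-ene butenolide (5R,6R,10R)
Conditions: pyridinium chlorochromate, NaOAc, 4 Å MS, CH2Cl2, 23 °C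
Reagents that add atoms: pyridinium chlorochromate, [O-][Cr](=O)(=O)Cl.c1cc[nH+]cc1
Why: Babler–Dauben oxidative transposition; the chromate ester of the tertiary allylic alcohol shifts from C9 to C7 and is oxidised to the ketone, giving the tetrasubstituted C8=C9 enone. Only one allyl system remains because the vinyl group was consumed in step 8.

Step 10
Reactants: 14 6-O-triethylsilyl-7-oxo-8-ene butenolide
Product: 16 6-O-triethylsilyl ether of the target (13S), via tertiary pinacol boronate 15 (not isolated)
Conditions: CuCl (5 mol %), (S,S)-QuinoxP* (6 mol %), NaOt-Bu (10 mol %), B2pin2, MeOH, THF, 0 °C; then NaBO3·4H2O, THF/H2O, 0 to 23 °C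
Reagents that add atoms: bis(pinacolato)diboron, CC1(C)OB(OC1(C)C)B1OC(C)(C)C(C)(C)O1; sodium perborate, [Na+].[Na+].O[B-]1(O)OO[B-](O)(O)OO1
Why: Copper-catalysed enantioselective conjugate borylation, known for β,β-disubstituted unsaturated esters and β-substituted cyclic enones, places boron on the Si face of C13 under ligand control, and oxidation replaces B by OH with retention. The ring enone has a tetrasubstituted β-carbon next to the quaternary C10 and should not react.

Step 11
Reactants: 16 6-O-triethylsilyl ether of the target
Product: 17 target CNP0324736.4 (5R,6R,10R,13S)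
Conditions: HF·pyridine, THF, 0 °C
Reagents that add atoms: none
Why: Fluoride-assisted desilylation under mildly acidic conditions. No base is present, so C6 should not epimerise through the enediol and C13-OH should not be lost by E1cB.

## Compound list

1 | (S)-(+)-carvone | CC=1C(=O)C[C@@H](C(C)=C)CC=1 | starting material
2 | (5S,6R)-2,6-dimethyl-5-(prop-1-en-2-yl)cyclohex-2-en-1-one | CC=1C(=O)[C@H](C)[C@@H](C(C)=C)CC=1 | intermediate
3 | 1,3-diiodopropane | ICCCI | starting material
4 | (5R,6R)-6-(3-iodopropyl)-2,6-dimethyl-5-(prop-1-en-2-yl)cyclohex-2-en-1-one | CC=1C(=O)[C@](C)(CCCI)[C@@H](C(C)=C)CC=1 | intermediate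
5 | (4aR,8aR)-2,5,5,8a-tetramethyl-4a,5,6,7,8,8a-hexahydronaphthalen-1(4H)-one | CC=1C(=O)[C@]2(C)CCCC(C)(C)[C@H]2CC=1 | intermediate
6 | vinylmagnesium bromide | C=C[Mg]Br | starting material
7 | (1R,4aR,8aR)-1-ethenyl-2,5,5,8a-tetramethyl-1,4,4a,5,6,7,8,8a-octahydronaphthalen-1-ol | CC=1[C@](O)(C=C)[C@]2(C)CCCC(C)(C)[C@H]2CC=1 | intermediate
8 | (4R,4aR,8aR)-4-ethenyl-4-hydroxy-3,4a,8,8-tetramethyl-4a,5,6,7,8,8a-hexahydronaphthalen-1(4H)-one | CC=1[C@](O)(C=C)[C@]2(C)CCCC(C)(C)[C@H]2C(=O)C=1 | intermediate
9 | (1S,4R,4aR,8aR)-4-ethenyl-3,4a,8,8-tetramethyl-1,4,4a,5,6,7,8,8a-octahydronaphthalene-1,4-diol | CC=1[C@](O)(C=C)[C@]2(C)CCCC(C)(C)[C@H]2[C@@H](O)C=1 | intermediate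
10 | 6-O-triethylsilyl ether of 9 (labdane C6) | CC=1[C@](O)(C=C)[C@]2(C)CCCC(C)(C)[C@H]2[C@@H](O[Si](CC)(CC)CC)C=1 | intermediate
11 | 4-bromofuran-2(5H)-one | BrC1=CC(=O)OC1 | starting material
12 | B-alkyl-9-BBN adduct of 10 (boron on C12) | CC=1[C@](O)(CCB3C4CCCC3CCC4)[C@]2(C)CCCC(C)(C)[C@H]2[C@@H](O[Si](CC)(CC)CC)C=1 | intermediate
13 | 9-hydroxy-6-triethylsilyloxy-ent-labda-7,13-dien-15,16-olide | CC=1[C@](O)(CCC3=CC(=O)OC3)[C@]2(C)CCCC(C)(C)[C@H]2[C@@H](O[Si](CC)(CC)CC)C=1 | intermediate
14 | 7-oxo-6-triethylsilyloxy-ent-labda-8,13-dien-15,16-olide | CC1=C(CCC3=CC(=O)OC3)[C@]2(C)CCCC(C)(C)[C@H]2[C@@H](O[Si](CC)(CC)CC)C1=O | intermediate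
15 | (13R)-13-pinacolboryl derivative of 14 (C13=C14 saturated) | CC1=C(CC[C@@]3(B4OC(C)(C)C(C)(C)O4)COC(=O)C3)[C@]2(C)CCCC(C)(C)[C@H]2[C@@H](O[Si](CC)(CC)CC)C1=O | intermediate
16 | 6-O-triethylsilyl ether of the target (13S) | CC1=C(CC[C@@]3(O)COC(=O)C3)[C@]2(C)CCCC(C)(C)[C@H]2[C@@H](O[Si](CC)(CC)CC)C1=O | intermediate
17 | CNP0324736.4, (5R,6R,10R,13S)-6,13-dihydroxy-7-oxolabd-8-en-15,16-olide | CC1=C(CC[C@@]2(O)COC(=O)C2)[C@]2(C)CCCC(C)(C)[C@H]2[C@@H](O)C1=O | target

## Step count and least certain steps

Total step count: 11. Longest linear sequence: 11 steps (1 → 17). Compounds 3, 6 and 11 are purchased.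

**Step 3 (key step).**
- What may go wrong:
  - The C4 radical may be reduced before nickel captures it, which amounts to net hydrogenation of the isopropenyl group.
  - Reversible hydrogen abstraction from C5 may move the alkene to C4=C5 and erase the purchased stereocentre.
  - The manganese hydride may reduce the enone in a conjugate sense.
  - The iodide may undergo protodehalogenation.
  - All four are plausible because the ring-closing version of the dual catalysis has no direct model and the enone is a second hydrogen-atom acceptor.
- Fallback: it sets out from 4, returns at 5, and uses known reactions only.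
  - Kornblum oxidation (NaHCO3, DMSO, heat) converts the iodide into the aldehyde F1.
  - Tosylhydrazide condenses chemoselectively with the aldehyde to give the tosylhydrazone F2.
  - Fe(acac)3 and PhSiH3 in EtOH start a hydrogen-atom-transfer radical cyclisation in which the C4 radical adds 6-exo to the C=N carbon C3. This gives the bicyclic N-tosylhydrazine F3.
  - Warming with NaOAc in aqueous EtOH expels sulfinate and nitrogen in the manner of a Caglioti reduction and leaves CH2 at C3, which is 5.

**Step 2.**
- What may go wrong: substitution of an unactivated primary iodide by a hindered tetrasubstituted enolate may be slow. Elimination of HI from 3, O-alkylation and attack of the enolate on the product iodide may then compete.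
- Fallback: it sets out from 2, returns at 5, and so bypasses 4.
  - Alkylation with the far more reactive allyl bromide gives, with the same facial sense, the allyl ketone F4.
  - An aldehyde-selective Wacker-type oxidation of the hindered terminal alkene (PdCl2(PhCN)2, CuCl2·2H2O, AgNO2, O2, t-BuOH/MeNO2) gives the aldehyde F1.
  - The sequence described for step 3 then continues through the tosylhydrazone F2 and the N-tosylhydrazine F3 to 5.

**Step 5.**
- What may go wrong: hydrogen abstraction at C6 may be sluggish because C6 is neopentyl-like. Peroxyl radicals may then add to the vinyl group or oxidise C17, and the acid-labile bis-allylic alcohol may decompose.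
- Fallback: it sets out from 5, returns at 10, and changes the order of events so that oxidation precedes the C9 addition.
  - CrO3·3,5-dimethylpyrazole oxidises 5 at C6 to the trans-enedione F5.
  - Immediate Luche reduction at the C6 carbonyl, which is flanked by two CH groups instead of a quaternary and a methyl-bearing carbon, gives the hydroxy enone F6.
  - Et3SiOTf/2,6-lutidine gives the silyl ether F7.
  - Vinylmagnesium bromide adds to the remaining C9 ketone to give 10.

**Step 10.**
- What may go wrong: facial selectivity may be poor, because both β-substituents of the butenolide begin with a CH2 group. The newly formed hydroxyl may also be lost by β-elimination during the basic oxidation.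
- Fallback: it sets out from 10, returns at 16, and sets C13 by a Sharpless epoxidation instead. It also avoids the base-sensitive 11 of step 8.
  - 2-Bromoprop-2-en-1-ol is protected as the 4-methoxybenzyl ether F8.
  - The borane 12 made from 10 is coupled with F8 under the conditions of step 8 to give the carbinol F9.
  - Pyridinium chlorochromate transposes it to the enone F10.
  - DDQ frees the 2-substituted allylic alcohol F11.
  - Ti(Oi-Pr)4, D-(−)-diisopropyl tartrate and t-BuOOH give the (13R)-epoxy alcohol F12. The Payne rearrangement of this epoxy alcohol is degenerate and does not erode the configuration.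
  - Cyanide opens the epoxide at its CH2 terminus to give the dihydroxy nitrile F13.
  - F13 closes through the iminolactone and gives 16 on mildly acidic work-up.

## Further compounds

F1 | step 3 | 3-[(1R,6R)-1,3-dimethyl-2-oxo-6-(prop-1-en-2-yl)cyclohex-3-en-1-yl]propanal | CC=1C(=O)[C@](C)(CCC=O)[C@@H](C(C)=C)CC=1
F2 | step 3 | N-tosylhydrazone of F1 | CC=1C(=O)[C@](C)(CC/C=N/NS(=O)(=O)c2ccc(C)cc2)[C@@H](C(C)=C)CC=1
F3 | step 3 | 3-(2-tosylhydrazinyl) derivative of 5 (labdane C3, configuration at C3 open) | CC=1C(=O)[C@]2(C)CCC(NNS(=O)(=O)c3ccc(C)cc3)C(C)(C)[C@H]2CC=1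
F4 | step 2 | (5R,6R)-6-allyl-2,6-dimethyl-5-(prop-1-en-2-yl)cyclohex-2-en-1-one | CC=1C(=O)[C@](C)(CC=C)[C@@H](C(C)=C)CC=1
F5 | step 5 | (4aR,8aR)-2,5,5,8a-tetramethyl-4a,5,6,7,8,8a-hexahydronaphthalene-1,4-dione | CC=1C(=O)[C@]2(C)CCCC(C)(C)[C@H]2C(=O)C=1
F6 | step 5 | 6-hydroxy derivative of 5 (C6-OH axial, syn to C20) | CC=1C(=O)[C@]2(C)CCCC(C)(C)[C@H]2[C@@H](O)C=1
F7 | step 5 | 6-O-triethylsilyl ether of F6 | CC=1C(=O)[C@]2(C)CCCC(C)(C)[C@H]2[C@@H](O[Si](CC)(CC)CC)C=1
F8 | step 10 | 1-{[(2-bromoprop-2-en-1-yl)oxy]methyl}-4-methoxybenzene | C=C(Br)COCc1ccc(OC)cc1
F9 | step 10 | C9 carbinol with the side chain CH2CH2C(=CH2)CH2OPMB | CC=1[C@](O)(CCC(=C)COCc3ccc(OC)cc3)[C@]2(C)CCCC(C)(C)[C@H]2[C@@H](O[Si](CC)(CC)CC)C=1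
F10 | step 10 | 7-oxo-8-ene with the side chain CH2CH2C(=CH2)CH2OPMB | CC1=C(CCC(=C)COCc3ccc(OC)cc3)[C@]2(C)CCCC(C)(C)[C@H]2[C@@H](O[Si](CC)(CC)CC)C1=O
F11 | step 10 | 7-oxo-8-ene with the side chain CH2CH2C(=CH2)CH2OH | CC1=C(CCC(=C)CO)[C@]2(C)CCCC(C)(C)[C@H]2[C@@H](O[Si](CC)(CC)CC)C1=O
F12 | step 10 | (13R)-13,14-epoxy-16-ol | CC1=C(CC[C@@]3(CO)CO3)[C@]2(C)CCCC(C)(C)[C@H]2[C@@H](O[Si](CC)(CC)CC)C1=O
F13 | step 10 | (13S)-13,16-dihydroxy-15-nitrile | CC1=C(CC[C@@](O)(CO)CC#N)[C@]2(C)CCCC(C)(C)[C@H]2[C@@H](O[Si](CC)(CC)CC)C1=O
A1 | alternative 1 | (3E,7E)-homofarnesic acid | CC(C)=CCC/C(C)=C/CC/C(C)=C/CC(=O)O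
A2 | alternative 1 | ent-sclareolide | C[C@@]12CCCC([C@H]1CC[C@]3([C@H]2CC(=O)O3)C)(C)C
A3 | alternative 1 | (+)-sclareolide | C[C@]12CCCC([C@@H]1CC[C@@]3([C@@H]2CC(=O)O3)C)(C)C
A4 | alternative 2 | 2,6-dimethyl-1,4-benzoquinone | CC1=CC(=O)C=C(C)C1=O
A5 | alternative 2 | 4-methylpenta-1,3-diene | CC(C)=CC=C
A6 | alternative 2 | (4aS,8aR)-2,5,5,8a-tetramethyl-4a,5,8,8a-tetrahydronaphthalene-1,4-dione (cis-fused) | CC=1C(=O)[C@]2(C)CC=CC(C)(C)[C@@H]2C(=O)C=1
A7 | alternative 3 | (E,E,E)-geranylgeranyl diphosphate | CC(C)=CCC/C(C)=C/CC/C(C)=C/CC/C(C)=C/COP(=O)(O)OP(=O)(O)O
A8 | alternative 3 | ent-copalyl diphosphate | C=C1[C@@H](CC/C(C)=C/COP(=O)(O)OP(=O)(O)O)[C@]2(C)CCCC(C)(C)[C@H]2CC1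
A9 | alternative 3 | ent-copalol | C=C1[C@@H](CC/C(C)=C/CO)[C@]2(C)CCCC(C)(C)[C@H]2CC1
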